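You have 3 questions on this flask: a solid substrate dissolves to starting material, starting material meets dissolved gas to give target, and it also parks reversibly as dormant form.

solid substrate 0.14 M; gas phase 6.9 mM (held); time 10 d

- how much target there is at 10 d, in percent of the solid substrate charged
- the change that raises the amount of target at 10 d, in percent of the solid substrate charged most ("none" if none brings more than 2 percentage points) (maple / larch / elm / oak / none)
- amount of target at 10 d, in percent of the solid substrate charged, after oak

- maple: doubling the transfer coefficient of step 4, all else as stated
- larch: doubling the saturation concentration of gas phase, all else as stated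
- elm: doubling the solubility in step 3, all else as stated
- oak: doubling the dissolution coefficient of step 3, all else as stated

- solid, in amounts per volume of the solution: solid substrate
- at the start none of the gas is dissolved
- at the start none of the solid substrate is in solution
- run time (flask): 10 d

    starting material + dissolved gas → target (k1 = 2.03 × 10⁻⁴ L mol⁻¹ s⁻¹)
    starting material ⇌ dormant form (K2 = 0.48, k2 = 2.51 × 10⁻⁶ s⁻¹)
    solid substrate ⇌ starting material, rate k3*(cs3 - [starting material]) while solid is left; crystals form when [starting material] > cs3 (cs3 = 0.12 M, k3 = 7.80 × 10⁻⁶ s⁻¹)
    gas phase ⇌ dissolved gas, rate k4*(csat - [dissolved gas]) (k4 = 1.43 × 10⁻⁴ s⁻¹, csat = 6.9 mM)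
    dissolved gas + target → over-reacted product (k5 = 5.27 × 10⁻⁶ L mol⁻¹ s⁻¹)

I begin with the balance of the reagent held at the smaller concentration, the dissolved gas (6.9 mM against 0.14 M of solid). It puts [dissolved gas] at saturation divided by one plus consumption over transfer. Even with the whole charge dissolved and free, consumption at 2.84 × 10⁻⁵ s⁻¹ is less than transfer at 1.43 × 10⁻⁴ s⁻¹, so I take [dissolved gas] as saturated and the reaction as pseudo-first-order in starting material.

Dormant form relaxes with half-life 1.04 d, shorter than the run, so I count a free share of 67.6 %. The conversion time, one over rate constant times saturation concentration times free share, is 12.2 d. Dissolving at its full rate, the charge takes 1.73 d, which I subtract as a lag.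

That gives me 49.1 % of target. Oak halves the dissolving time and gives 52.6 %, and larch, which halves the conversion time, gives 74.1 %, more than oak.

The forecast says 48.7 % (46 % to 51.5 %), larch, and 50.9 % after oak (48 % to 54 %), and one of its grounds is that “Gas transfer is fast compared with consumption”. Its oak figure is lower than my 52.6 %.

The simulation gives 48.0 %, larch with a gain of 23 percentage points, and 50.1 % after oak.

This flask at 10.0 d holds [dissolved gas] at 0.00646 M, with 32.8 % as starting material and 18.5 % as dormant form. Those amounts put the conversion time of this flask at that moment at 13.8 d, longer than the 12.2 d I reckoned. The neighbouring flask holds 0.056 M of solid substrate, so its lag is shorter, at 0.692 d. With a conversion time of 12.2 d, the reckoning gives 53.3 % for the neighbouring flask, and its simulation gives 53.1 %, with [dissolved gas] at 0.00674 M.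

The rate constants are assumed; the flask was simulated.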